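The data were computed for substances that don't exist, noise included.

**The charge.** A small charge of single-handed catalyst, 1.0 mM against 0.20 M of each substrate, stands in a stirred flask under held gas. You have its first 50.0 h and want what follows.

- south-west: left-handed substrate 0.20 M; right-handed substrate 0.20 M; gas 6.5 mM (held); catalyst 1 mM; the very flask that is asked about, followed so far
- flask: left-handed substrate 0.20 M; gas 6.5 mM (held); catalyst 1.0 mM; right-handed substrate 0.20 M; time 10 d

south-west run (percent of the left-handed substrate and right-handed substrate together charged)

| time / h | left-handed product / % | right-handed product / % |
|---|---|---|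
| 2.50 | 2.6 | 1.1 |
| 8.00 | 3.6 | 0 |
| 15.0 | 6.6 | 0.3 |
| 20.0 | 8.9 | 1.5 |
| 30.0 | 10.7 | 1.0 |
| 40.0 | 12.6 | 0 |
| 50.0 | 14.7 | 1.7 |

(scatter of a reading: 1 percentage point)

- catalyst is single-handed; left-handed substrate and right-handed substrate are mirror images of each other, charged as a racemate, each of them at the stated concentration
- at the start none of the gas is in solution
- an excess is the difference of the two amounts in percent of their sum
- an excess is below zero if the other one leads

- excess of left-handed product over right-handed product in the product at 25 h
- excess of left-handed product over right-handed product in the product at 10 d
- part of the left-handed substrate and right-handed substrate charged together that has reacted at 10 d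

**Zero of scale.** Weight each reading by its time, and the run gives 12.3 of left-handed product per right-handed product: this is the selectivity factor, that ratio while the two substrates stand equal. A factor of 1 is the symmetric case, with excess zero. With the two substrates equal, the excess is the factor less one over the factor plus one, here 85.0%. It is a loose reading, since the right-handed values, none above 1.7%, scatter by 1 percentage point.

**The curve.** In the south-west run, left-handed product reads 8.9% after the first 20.0 h and gains 5.8 points in the next 30.0 h, so the readings, with their scatter, show a knee near that time. Carried straight on, that tail reaches the left-handed charge, half of the two together, at 9.69 d, just before 10 d, and gives 51.4% at 10 d. Passing that mark takes right-handed substrate turning left-handed, which no reading tests. I commit to that turning, which in my reckoning keeps the two substrates about equal: the excess stays at 85.0% from 25 h to 10 d, with 55.6% reacted at 10 d.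

**The forecast.** It says “Product inhibition lands in between” and gives an excess of 87% at 25 h and 81% at 10 d, with 29% reacted at 10 d, where I stay at 85.0% and 55.6%.

**The flask.** It gives 87.7% at 25 h, 87.6% at 10 d, and 53.1% reacted.

    reagent + catalyst + left-handed substrate → catalyst + left-handed product (k = 2400 M⁻² h⁻¹)
    reagent + catalyst + right-handed substrate → catalyst + right-handed product (k = 150 M⁻² h⁻¹)
    left-handed substrate ⇌ right-handed substrate (k = 0.0490 h⁻¹)
    gas ⇌ reagent, rate k4*(csat - [reagent]) (kL = 0.920 h⁻¹)
    catalyst ⇌ dormant form (K = 1.30, k = 0.0430 h⁻¹)

**Factor reused.** The half-life of left-handed substrate by its forward step to right-handed substrate alone, the way back not counted, is 0.59 d, shorter than 10 d. The factor 12.3 turns 53.1% reacted into 3.99% right-handed product, and this flask holds 3.29% at 10.0 d. In the neighbour flask with 6.0 × 10⁻⁴ M of catalyst, 38.3% reacted at 10 d gives 2.88% by the same factor, and it holds 2.33%.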